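If two flasks end at the same volume, compare them by the fraction of X that stands left when they are read; whether E's share follows that fraction is what the fed runs have to show.

| flask | Q | X | remark | time |
|---|---|---|---|---|
| winter | 0.0061 M (fed, over 5.0 min) | 0.025 M | run made earlier; the fed solution adds 1.0 times the starting volume |  |
| noon | 0.0091 M (fed, over 5.0 min) | 0.025 M | run made earlier; the fed solution adds 1.0 times the starting volume |  |
| midnight | 0.017 M (fed, over 5.0 min) | 0.025 M | run made earlier; the fed solution adds 1.0 times the starting volume |  |
| Friday's | 0.020 M | 0.0250 M | everything together at the start, the whole solution of Q included, so that from the start the volume is larger by 1.0 times the starting volume | 2.5 min |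
| Tuesday's | 0.0050 M (fed, over 5.0 min) | 0.0250 M | the fed solution adds 1.0 times the starting volume | 5.0 min |

- winter (time / min: E / %, G / %): 0.417: 0, 0; 0.833: 4, 7; 1.33: 6, 8; 2.50: 6, 13; 5.00: 11, 37
- noon (time / min: E / %, G / %): 0.417: 1, 0; 1.33: 3, 3; 2.50: 6, 13; 4.00: 10, 26; 5.00: 14, 34
- midnight (time / min: E / %, G / %): 0.417: 2, 1; 0.833: 3, 2; 1.33: 2, 4; 2.50: 3, 12; 5.00: 10, 34

(scatter of a reading: 2 percentage points)

- amounts are per litre of the starting volume; all of the dose is in the solution fed
- the earlier runs were read with a standard deviation of 2 percentage points
- percentages count the whole charge, also what has not yet gone in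
- a reading or a percentage of E counts all its forms, free or not

* which one finishes higher in share of E in all that became E or G ("neither" within 2 percentage points) (Friday's / Tuesday's / neither)
* share of E in all that became E or G, Friday's
* share of E in all that became E or G, Tuesday's

Call that fraction f: one minus Q charged per X charged, times the fraction of the charge found as E or G, taking one X per Q turned over. At 5.0 min the three fed runs give:

| run | f | share of E |
|---|---|---|
| winter | 0.883 | 22.9% |
| noon | 0.825 | 29.2% |
| midnight | 0.701 | 22.7% |

The percentages barely move with the dose, so Q behaves as pseudo-first-order, and you can carry a conversion across doses. Tuesday's is fed like winter, so its f is 0.904, above winter's.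

Friday's looks harder, but fed Q has stood 2.50 min on average by the last reading, which matches Friday's time. Taking midnight's conversion, Friday's f, the fraction of its X left after one X per Q turned over, is 0.648, below midnight's.

One objection is that Friday's Q meets thinned X from the start, so this conversion may run high. But it would have to fall to about half, 21.8%, before f reached noon's.

A second objection is that Friday's is read earlier. Its volume is already full, though, so equal f means equal X concentration. The pooled share also falls from 28.3% at 2.50 min to 25.0% at 5.00 min as X thins.

So you take midnight's 22.7% for Friday's and pooled winter and noon, 26.0%, for Tuesday's. The gap of 3.3 percentage points is weak against readings scattering by 2 points.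

The forecast, on the ground that “E seems to favour high X”, says Tuesday's, with 20% for Friday's, lower than this reckoning, and 26% for Tuesday's.

Friday's gives 22.3% and Tuesday's 26.8%, so Tuesday's finishes higher.

    Q + X → L + Z (k = 0.650 M⁻¹ s⁻¹)
    L ⇌ E (K = 0.410, k = 0.600 s⁻¹)
    L ⇌ G (K = 2.50, k = 0.130 s⁻¹)
    X + E ⇌ J, settled at all times (K = 100 M⁻¹)

The main reason Friday's share stands so low is the back reaction of E to L: without it, Friday's share reaches 98.4%. Friday's falling X is a part of the rest: held at its level, the share there reaches 28.3%. Reckoned from Friday's own E and G, f is 0.658, against 0.648 beforehand, and a flask fed like Tuesday's but with 0.800 Q per X has f of 0.667 and ends at 22.6%.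

The data stem from a simulated flask for substances that don't exist.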